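The target is two identical 2-isobutyryl-4,4-dimethylcyclohexane-1,3,5-trione rings (rings A and A′; C1 carbonyl, C2 acyl-bearing, C3, C4 quaternary, C5, C6) joined by a CH2 at C6. The route rests on closing each ring at its most hindered bond, C4–C5, by an intramolecular Claisen condensation of a linear 3,5-dioxo ester whose isopropyl methine becomes C4 and whose ester carbon becomes C5, building the carbocycle and its quaternary carbon in one operation. The step exploits the alternating 1,3,5-tricarbonyl pattern of ring A, with C4 flanked by two carbonyls that enolize outward, and the mirror plane through C4 and C1, which keeps C2 and C6 equivalent until acylation and formaldehyde coupling.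

Key step: step 2

Remark: all cyclic triketones are written as one of several rapidly interconverting enol tautomers; the target has no stereocentre, so no step needs stereocontrol.

Step 1
Reactants: 1 methyl acetoacetate; 2 N-methoxy-N-methylisobutyramide
Product: 3 methyl 6-methyl-3,5-dioxoheptanoate
Conditions: LiN(iPr)2 (2.2 equiv), THF, 0 °C; then 2, −78 °C to rt; aq. HCl
Reagents that add atoms: none
Why: The γ-carbanion of the acetoacetate dianion should be acylated by the N-methoxy-N-methyl amide (Claisen-type acylation of a β-keto ester dianion), the chelated tetrahedral adduct preventing over-addition until the acidic work-up.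

Step 2
Reactants: 3 methyl 6-methyl-3,5-dioxoheptanoate
Product: 4 filicinic acid (3,5-dihydroxy-4,4-dimethylcyclohexa-2,5-dien-1-one, enol form of 2,2-dimethylcyclohexane-1,3,5-trione)
Conditions: NaOMe (3 equiv), MeOH, 150–185 °C (sealed vessel); then aq. HCl
Reagents that add atoms: none
Why: Under NaOMe the diketo ester rests as its dianion (chain carbons 2 and 4 deprotonated), which equilibrates with the tautomer enolized at the isopropyl methine (chain carbon 6); this tertiary enolate adds to the ester carbonyl (chain carbon 1) and expels methoxide, so that the methine carbon becomes ring C4 and the ester carbon becomes ring C5 (intramolecular Claisen condensation, Dieckmann type). The closest known reactions are the alkoxide-mediated ring closures of δ-keto esters to cyclohexane-1,3-diones (dimedone synthesis) and of 3,5-dioxoalkanoates to cyclohexane-1,3,5-triones. The six-membered ring closes in a 6-(enolexo)-exo-trig mode, and no stereocentre is formed. A Claisen condensation at a tertiary carbon normally reverts, but here both carbonyls flanking C4 enolize outward, so the product should leave the equilibrium as the doubly deprotonated vinylogous acid. The step needs C- over O-acylation and closure over chain cleavage: the methine is the only carbon that can reach the ester through a six-membered transition state (the other two acidic carbons would give four-membered rings), and methoxide in methanol should keep the competing enol lactone (2-pyranone) and any retro-Claisen fragments in equilibrium with the open chain, from which only the carbocycle is withdrawn.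

Step 3
Reactants: 4 filicinic acid; 5 isobutyryl chloride
Product: 7 isobutyrylfilicinic acid, via filicinic acid O-isobutyrate 6 (not isolated)
Conditions: 5 (1.0 equiv), Et3N (2.2 equiv), CH2Cl2, 0 °C; then DMAP (0.2 equiv), rt; aq. HCl
Reagents that add atoms: none
Why: O-Acylation of the vinylogous acid to enol ester 6 and DMAP-catalysed O-to-C acyl migration (Fries-type rearrangement of cyclic 1,3-dione enol esters) should give the hydrogen-bonded 2-acyl trione; the two ring CH positions of 4 are equivalent, so no regiochemical choice arises, and the first acyl group deactivates the ring towards a second.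

Step 4
Reactants: 7 isobutyrylfilicinic acid (2 equiv); 8 formaldehyde
Product: 11 target (methylene-bridged dimer, albaspidin type), via hydroxymethyl adduct 9 (not isolated), via methylidene trione 10 (not isolated)
Conditions: 37% aq. HCHO (0.5 equiv), 1% aq. KOH, rt; then aq. HCl
Reagents that add atoms: none
Why: Hydroxymethylation of the only free ring CH (aldol addition to formaldehyde), dehydration to enone 10 and conjugate addition of a second enolate of 7 (Knoevenagel–Michael sequence) should give the methylene-bridged dimer, which cannot react further because no ring CH remains.

Compound list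
1 | methyl acetoacetate (methyl 3-oxobutanoate) | COC(=O)CC(C)=O | starting material
2 | N-methoxy-N-methylisobutyramide (N-methoxy-N,2-dimethylpropanamide) | CC(C)C(=O)N(C)OC | starting material
3 | methyl 6-methyl-3,5-dioxoheptanoate | COC(=O)CC(=O)CC(=O)C(C)C | intermediate
4 | filicinic acid (3,5-dihydroxy-4,4-dimethylcyclohexa-2,5-dien-1-one) | CC1(C)C(O)=CC(=O)C=C1O | intermediate
5 | isobutyryl chloride (2-methylpropanoyl chloride) | CC(C)C(Cl)=O | starting material
6 | filicinic acid O-isobutyrate (5-hydroxy-6,6-dimethyl-3-oxocyclohexa-1,4-dien-1-yl 2-methylpropanoate) | CC(C)C(=O)OC1=CC(=O)C=C(O)C1(C)C | intermediate (not isolated)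
7 | isobutyrylfilicinic acid (3,5-dihydroxy-4,4-dimethyl-2-(2-methylpropanoyl)cyclohexa-2,5-dien-1-one) | CC(C)C(=O)C1=C(O)C(C)(C)C(O)=CC1=O | intermediate
8 | formaldehyde | C=O | starting material
9 | hydroxymethyl adduct (3,5-dihydroxy-6-(hydroxymethyl)-4,4-dimethyl-2-(2-methylpropanoyl)cyclohexa-2,5-dien-1-one) | CC(C)C(=O)C1=C(O)C(C)(C)C(O)=C(CO)C1=O | intermediate (not isolated)
10 | methylidene trione (5-hydroxy-6,6-dimethyl-2-methylidene-4-(2-methylpropanoyl)cyclohex-4-ene-1,3-dione) | CC(C)C(=O)C1=C(O)C(C)(C)C(=O)C(=C)C1=O | intermediate (not isolated)
11 | 2,2'-methylenebis[3,5-dihydroxy-4,4-dimethyl-6-(2-methylpropanoyl)cyclohexa-2,5-dien-1-one] | CC(C)C(=O)C1=C(O)C(C)(C)C(O)=C(CC2=C(O)C(C)(C)C(O)=C(C(=O)C(C)C)C2=O)C1=O | target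

Total step count: 4. Longest linear sequence: 4 steps (1 → 3 → 4 → 7 → 11).

Steps most likely to fail

Step 2. Enolization at the hindered methine of a dianion whose ester is partly deactivated may be too slow, so that enol-lactonization on work-up or thermal chain cleavage takes over. The fallback sets out from 1 and comes back at 4, bringing the quaternary carbon in already bonded to the ester and closing the ring from the other side. Double C-methylation of 1 (MeI, K2CO3, acetone) should give methyl 2,2-dimethyl-3-oxobutanoate F1. Its kinetic methyl-ketone enolate (LiN(iPr)2, 2 equiv, THF, −78 °C) should be acylated by ethyl acetate to methyl 2,2-dimethyl-3,5-dioxohexanoate F2. Treating F2 with LiN(iPr)2 (2.2 equiv, THF, −78 to 0 °C) should give the diketone dianion, whose terminal methyl carbanion closes onto the ester, which has no α-hydrogen, to give 4 after acidification.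

Step 3. O-Acylation may not be followed by clean migration to carbon, and a second acylation at the other equivalent ring CH may compete. The fallback sets out from 5 and comes back at 7, placing the acyl group on an aromatic ring first. Friedel–Crafts acylation of commercial phloroglucinol (benzene-1,3,5-triol, Oc1cc(O)cc(O)c1) with 5 (AlCl3, PhNO2, rt) should give phlorisobutyrophenone F3. Dearomatizing geminal C-methylation of F3 (MeI, NaOMe, MeOH, 0 °C to rt) should then give 7.

Step 4. The stoichiometry of the one-pot bridging may be hard to control, leaving hydroxymethylated monomer or letting the enone intermediate add water instead of the second ring. The fallback sets out from 7 and comes back at 11, separating electrophile formation from coupling. Mannich reaction of 7 with 8 and dimethylamine (CNC; EtOH, rt) should give the Mannich base 6-[(dimethylamino)methyl]-3,5-dihydroxy-4,4-dimethyl-2-(2-methylpropanoyl)cyclohexa-2,5-dien-1-one F4. Heating F4 with one further equivalent of 7 (dioxane, reflux) should release dimethylamine, generate enone 10 slowly and let it be trapped by 7 to give 11.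

Further compounds
F1 | step 2 | methyl 2,2-dimethyl-3-oxobutanoate | COC(=O)C(C)(C)C(C)=O
F2 | step 2 | methyl 2,2-dimethyl-3,5-dioxohexanoate | COC(=O)C(C)(C)C(=O)CC(C)=O
F3 | step 3 | phlorisobutyrophenone (2-methyl-1-(2,4,6-trihydroxyphenyl)propan-1-one) | CC(C)C(=O)c1c(O)cc(O)cc1O
F4 | step 4 | 6-[(dimethylamino)methyl]-3,5-dihydroxy-4,4-dimethyl-2-(2-methylpropanoyl)cyclohexa-2,5-dien-1-one | CC(C)C(=O)C1=C(O)C(C)(C)C(O)=C(CN(C)C)C1=O
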